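Winter's 16.7% of target, read at 8.00 h with c(substrate) = 0.27 M and c(reagent) = 0.27 M, is the number you hold against the three runs at c(reagent) = 0.54 M, and you need that comparison to rank these four flasks.

| flask | substrate | reagent | remark | time |
|---|---|---|---|---|
| dusk | 0.11 M | 0.54 M | run made earlier |  |
| midnight | 0.42 M | 0.54 M | run made earlier |  |
| summer | 1.1 M | 0.54 M | run made earlier |  |
| winter | 0.27 M | 0.27 M | run made earlier |  |
| grey | 0.27 M | 0.540 M |  | 8.0 h |
| blue | 1.0 M | 0.400 M |  | 8.0 h |
| green | 0.15 M | 0.250 M |  | 8.0 h |
| teal | 0.50 M | 0.400 M |  | 8.0 h |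

| run | time / h | target / % |
|---|---|---|
| dusk | 0.667 | 6.4 |
| dusk | 1.33 | 10.9 |
| dusk | 2.50 | 17.6 |
| dusk | 4.00 | 22.4 |
| dusk | 8.00 | 28.9 |
| midnight | 0.667 | 5.8 |
| midnight | 1.33 | 11.1 |
| midnight | 2.50 | 17.5 |
| midnight | 4.00 | 20.8 |
| midnight | 8.00 | 23.9 |
| summer | 1.50 | 11.3 |
| summer | 3.00 | 15.4 |
| summer | 5.00 | 17.7 |
| summer | 6.00 | 17.1 |
| summer | 8.00 | 17.7 |
| winter | 0.667 | 2.6 |
| winter | 2.00 | 7.0 |
| winter | 4.00 | 12.2 |
| winter | 6.00 | 14.8 |
| winter | 8.00 | 16.7 |

(readings scatter by 0.5 percentage points)

- the flasks put in order of amount of target, in percent of the substrate charged, best first, at 8.0 h (grey / blue / green / teal)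
- the amount of target, in percent of the substrate charged of the flask you put first, at 8.0 h
- the amount of target, in percent of the substrate charged of the flask you put last, at 8.0 h



Grey has winter's substrate and twice its reagent, and a straight interpolation between dusk and midnight puts grey at 26.3%. I therefore treat reagent as a correction to the yield at c(reagent) = 0.540 M: the reagent exponent n, an apparent order in reagent for the yield at fixed time and substrate, is the logarithm of the yield ratio over the logarithm of the reagent ratio, here 0.656. Interpolating to each flask's substrate and multiplying by the reagent ratio raised to n, my own reckoning gives teal 19.0%, green 17.0% and blue 15.3%.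

The forecast reads grey > teal > green > blue, with 26% first and 14.6% last, its lower-reagent flasks reached by “Scaling to lower reagent using winter”; my order is the same, but my blue stands higher than its last value.

The flask gives grey > teal > green > blue, with grey at 26.9% and blue at 13.9%, and the scheme behind it is this:

    substrate + reagent → target (k = 0.180 M⁻¹ h⁻¹)
    substrate + reagent → isomer of the product (k = 0.0690 M⁻¹ h⁻¹)
    target → over-reaction product (k = 0.100 h⁻¹)

That order belongs to 8.0 h: at 80.0 h grey holds 0.350% of target, less than green's 1.71%. Now start n from grey's 26.9%: for the neighbour like grey but with c(reagent) = 0.32 M, n predicts 19.1%, and that flask holds 18.8%.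

The data stem from a simulated flask for an exercise; noise was put on by code.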